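The tetralin ring is closed last at C2–C3, the bond between its two non-benzylic CH2 groups (tetralin numbering: C1 carbinol, C4 diarylmethine; ring A is the methoxybenzene ring). A primary radical at C2, released from an (R)-bromohydrin silyl ether, adds 6-endo to the CH2 terminus C3 of a 1,1-diarylethene that links ring A to the naphthol ring. The step exploits that C4 carries two arenes: the diarylmethyl radical makes 6-endo closure the only productive path, and hydrogen-atom transfer to C4 anti to the pseudoaxial C1 silyloxy group sets the cis-1,4 relation. The precursor is open-chain: a CBS-derived bromohydrin and a naphthylvinyl group on neighbouring positions of one anisole ring.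

Key step: step 9

Remark: 8-methoxynaphthalen-1-ol (3) and 1,1-bis(pinacolatoboryl)ethene (6) are taken as catalogue compounds. Atom labels C1 to C8a follow the tetralin numbering of the target (C5 carries the methoxy group).

Step 1
Reactants: 1 1-(2-hydroxy-3-methoxyphenyl)ethan-1-one
Product: 2 2-acetyl-6-methoxyphenyl trifluoromethanesulfonate
Conditions: Tf2O, pyridine, CH2Cl2, 0 °C
Reagents that add atoms: triflic anhydride, O=S(=O)(OS(=O)(=O)C(F)(F)F)C(F)(F)F
Why: O-sulfonylation (triflation) of the phenol turns the ring position between the acetyl and methoxy groups into a cross-coupling handle.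

Step 2
Reactants: 3 8-methoxynaphthalen-1-ol
Product: 4 4-bromo-8-methoxynaphthalen-1-ol
Conditions: NBS (1.0 equiv), MeCN, −20 to 0 °C
Reagents that add atoms: N-bromosuccinimide, O=C1CCC(=O)N1Br
Why: Electrophilic aromatic bromination, in which the free hydroxyl group as the strongest donor should direct NBS to its para position, with low temperature and one equivalent holding back ortho and double bromination.

Step 3
Reactants: 4 4-bromo-8-methoxynaphthalen-1-ol
Product: 5 [(4-bromo-8-methoxynaphthalen-1-yl)oxy]triisopropylsilane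
Conditions: TIPSOTf, 2,6-lutidine, CH2Cl2, 0 °C to rt
Reagents that add atoms: triisopropylsilyl triflate, CC(C)[Si](OS(=O)(=O)C(F)(F)F)(C(C)C)C(C)C
Why: Silylation of the peri-hindered naphthol with the reactive silyl triflate gives an aryl TIPS ether that should survive both couplings, the enolization and the radical step.

Step 4
Reactants: 5 [(4-bromo-8-methoxynaphthalen-1-yl)oxy]triisopropylsilane; 6 2,2'-(ethene-1,1-diyl)bis(4,4,5,5-tetramethyl-1,3,2-dioxaborolane)
Product: 7 triisopropyl({8-methoxy-4-[1-(4,4,5,5-tetramethyl-1,3,2-dioxaborolan-2-yl)ethenyl]naphthalen-1-yl}oxy)silane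
Conditions: Pd(OAc)2 (5 mol %), SPhos (10 mol %), K3PO4, THF/H2O, 45 °C, 6 in excess (2.5 equiv)
Reagents that add atoms: none
Why: Suzuki–Miyaura coupling of a geminal bis(boronate), in which the excess of 6 and the greater hindrance of the α-aryl alkenylboronate product should hold the reaction at monoarylation.

Step 5
Reactants: 2 2-acetyl-6-methoxyphenyl trifluoromethanesulfonate; 7 triisopropyl({8-methoxy-4-[1-(4,4,5,5-tetramethyl-1,3,2-dioxaborolan-2-yl)ethenyl]naphthalen-1-yl}oxy)silane
Product: 8 1-[3-methoxy-2-(1-{5-methoxy-4-[(triisopropylsilyl)oxy]naphthalen-1-yl}ethenyl)phenyl]ethan-1-one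
Conditions: Pd2(dba)3 (2.5 mol %), SPhos (10 mol %), K3PO4, toluene/H2O, 90 °C
Reagents that add atoms: none
Why: Suzuki–Miyaura coupling of an electron-poor aryl triflate with an alkenylboronate, with a dialkylbiarylphosphine ligand chosen for the doubly ortho-substituted triflate and the α-branched boronate.

Step 6
Reactants: 8 1-[3-methoxy-2-(1-{5-methoxy-4-[(triisopropylsilyl)oxy]naphthalen-1-yl}ethenyl)phenyl]ethan-1-one
Product: 10 2-bromo-1-[3-methoxy-2-(1-{5-methoxy-4-[(triisopropylsilyl)oxy]naphthalen-1-yl}ethenyl)phenyl]ethan-1-one, via trimethylsilyl enol ether 9 (not isolated)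
Conditions: TMSOTf, Et3N, CH2Cl2, 0 °C; then NBS (1.0 equiv), THF, −78 °C
Reagents that add atoms: N-bromosuccinimide, O=C1CCC(=O)N1Br; trimethylsilyl triflate, C[Si](C)(C)OS(=O)(=O)C(F)(F)F (its silyl group is carried only by 9)
Why: Silyl enol ether formation (only the methyl group can enolize) followed by α-bromination with NBS at −78 °C, where the enol ether should react far faster than the hindered 1,1-diarylethene or the naphthalene ring.

Step 7
Reactants: 10 2-bromo-1-[3-methoxy-2-(1-{5-methoxy-4-[(triisopropylsilyl)oxy]naphthalen-1-yl}ethenyl)phenyl]ethan-1-one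
Product: 11 (1R)-2-bromo-1-[3-methoxy-2-(1-{5-methoxy-4-[(triisopropylsilyl)oxy]naphthalen-1-yl}ethenyl)phenyl]ethan-1-ol
Conditions: (R)-2-methyl-CBS-oxazaborolidine (20 mol %), catecholborane, toluene, −78 to −40 °C; pH 7 work-up
Reagents that add atoms: none
Why: Corey–Bakshi–Shibata reduction, in which the aryl group acts as the large and CH2Br as the small substituent so that the (R)-catalyst should give the (R)-bromohydrin (the sense known for α-haloacetophenones); catecholborane at low temperature leaves the alkene alone and the neutral work-up avoids epoxide formation.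

Step 8
Reactants: 11 (1R)-2-bromo-1-[3-methoxy-2-(1-{5-methoxy-4-[(triisopropylsilyl)oxy]naphthalen-1-yl}ethenyl)phenyl]ethan-1-ol
Product: 12 {[(1R)-2-bromo-1-{3-methoxy-2-[1-(5-methoxy-4-{[triisopropylsilyl]oxy}naphthalen-1-yl)ethenyl]phenyl}ethyl]oxy}(tert-butyl)dimethylsilane
Conditions: TBSOTf, 2,6-lutidine, CH2Cl2, −78 to 0 °C
Reagents that add atoms: tert-butyldimethylsilyl triflate, CC(C)(C)[Si](C)(C)OS(=O)(=O)C(F)(F)F
Why: Silylation of the secondary alcohol with a non-nucleophilic base (no epoxide closure) installs the bulky OTBS group that later steers the hydrogen-atom transfer.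

Step 9
Reactants: 12 {[(1R)-2-bromo-1-{3-methoxy-2-[1-(5-methoxy-4-{[triisopropylsilyl]oxy}naphthalen-1-yl)ethenyl]phenyl}ethyl]oxy}(tert-butyl)dimethylsilane
Product: 13 tert-butyl{[(1S,4S)-5-methoxy-4-{5-methoxy-4-[(triisopropylsilyl)oxy]naphthalen-1-yl}-1,2,3,4-tetrahydronaphthalen-1-yl]oxy}dimethylsilane
Conditions: Bu3SnH (1.3 equiv, syringe pump), AIBN (0.2 equiv), PhH (0.01 M), 80 °C
Reagents that add atoms: none
Why: Bu3Sn• abstracts bromine from 12 to give a primary β-silyloxyalkyl radical at C2, which adds to the terminal alkene carbon C3; the resulting tertiary diarylmethyl radical at C4 takes a hydrogen atom from Bu3SnH and so carries the chain. The closest known reaction type is the tin hydride mediated reductive cyclization of 5-substituted hex-5-enyl radicals, which close endo onto 1,1-disubstituted alkenes that bear a radical-stabilizing substituent. The six-membered carbocycle closes in the 6-endo-trig mode, because the 5-exo alternative would attack the fully substituted C4 and leave an unstabilized primary radical next to a quaternary carbon. C1 keeps the configuration from step 7; C4 is set in the hydrogen-atom transfer, where the OTBS group on C1 should sit pseudoaxial (peri strain with C8–H) so that the tin hydride approaches the planar C4 radical along the pseudoaxial trajectory anti to it, placing the new hydrogen trans and the naphthyl group cis to the C1 oxygen. The step needs endo regioselectivity (secured by the two aryl groups on C4), cyclization ahead of direct reduction (secured by slow addition at high dilution) and anti facial selectivity (secured by the bulky C1 silyl ether).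

Step 10
Reactants: 13 tert-butyl{[(1S,4S)-5-methoxy-4-{5-methoxy-4-[(triisopropylsilyl)oxy]naphthalen-1-yl}-1,2,3,4-tetrahydronaphthalen-1-yl]oxy}dimethylsilane
Product: 14 (1S,4S)-4-(4-hydroxy-5-methoxynaphthalen-1-yl)-5-methoxy-1,2,3,4-tetrahydronaphthalen-1-ol
Conditions: Bu4NF, AcOH, degassed THF, 0 °C to rt
Reagents that add atoms: none
Why: Fluoride-mediated desilylation should cleave both silyl ethers at once without touching either stereocenter, the acetic acid buffer protecting the electron-rich naphtholate from air oxidation and the benzylic alcohol from elimination.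

Compound list
1 | 1-(2-hydroxy-3-methoxyphenyl)ethan-1-one | CC(=O)c1cccc(OC)c1O | starting material
2 | 2-acetyl-6-methoxyphenyl trifluoromethanesulfonate | CC(=O)c1cccc(OC)c1OS(=O)(=O)C(F)(F)F | intermediate
3 | 8-methoxynaphthalen-1-ol | COc1cccc2cccc(O)c12 | starting material
4 | 4-bromo-8-methoxynaphthalen-1-ol | COc1cccc2c(Br)ccc(O)c12 | intermediate
5 | [(4-bromo-8-methoxynaphthalen-1-yl)oxy]triisopropylsilane | COc1cccc2c(Br)ccc(O[Si](C(C)C)(C(C)C)C(C)C)c12 | intermediate
6 | 2,2'-(ethene-1,1-diyl)bis(4,4,5,5-tetramethyl-1,3,2-dioxaborolane) | C=C(B1OC(C)(C)C(C)(C)O1)B1OC(C)(C)C(C)(C)O1 | starting material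
7 | triisopropyl({8-methoxy-4-[1-(4,4,5,5-tetramethyl-1,3,2-dioxaborolan-2-yl)ethenyl]naphthalen-1-yl}oxy)silane | C=C(B1OC(C)(C)C(C)(C)O1)c1ccc(O[Si](C(C)C)(C(C)C)C(C)C)c2c(OC)cccc12 | intermediate
8 | 1-[3-methoxy-2-(1-{5-methoxy-4-[(triisopropylsilyl)oxy]naphthalen-1-yl}ethenyl)phenyl]ethan-1-one | CC(=O)c1cccc(OC)c1C(=C)c1ccc(O[Si](C(C)C)(C(C)C)C(C)C)c2c(OC)cccc12 | intermediate
9 | trimethylsilyl enol ether of 8, trimethyl{[1-(3-methoxy-2-{1-[5-methoxy-4-(triisopropylsilyloxy)naphthalen-1-yl]ethenyl}phenyl)ethenyl]oxy}silane | C=C(O[Si](C)(C)C)c1cccc(OC)c1C(=C)c1ccc(O[Si](C(C)C)(C(C)C)C(C)C)c2c(OC)cccc12 | intermediate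
10 | 2-bromo-1-[3-methoxy-2-(1-{5-methoxy-4-[(triisopropylsilyl)oxy]naphthalen-1-yl}ethenyl)phenyl]ethan-1-one | BrCC(=O)c1cccc(OC)c1C(=C)c1ccc(O[Si](C(C)C)(C(C)C)C(C)C)c2c(OC)cccc12 | intermediate
11 | (1R)-2-bromo-1-[3-methoxy-2-(1-{5-methoxy-4-[(triisopropylsilyl)oxy]naphthalen-1-yl}ethenyl)phenyl]ethan-1-ol | BrC[C@H](O)c1cccc(OC)c1C(=C)c1ccc(O[Si](C(C)C)(C(C)C)C(C)C)c2c(OC)cccc12 | intermediate
12 | {[(1R)-2-bromo-1-{3-methoxy-2-[1-(5-methoxy-4-{[triisopropylsilyl]oxy}naphthalen-1-yl)ethenyl]phenyl}ethyl]oxy}(tert-butyl)dimethylsilane | BrC[C@H](O[Si](C)(C)C(C)(C)C)c1cccc(OC)c1C(=C)c1ccc(O[Si](C(C)C)(C(C)C)C(C)C)c2c(OC)cccc12 | intermediate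
13 | tert-butyl{[(1S,4S)-5-methoxy-4-{5-methoxy-4-[(triisopropylsilyl)oxy]naphthalen-1-yl}-1,2,3,4-tetrahydronaphthalen-1-yl]oxy}dimethylsilane | COc1cccc2c1[C@H](c1ccc(O[Si](C(C)C)(C(C)C)C(C)C)c3c(OC)cccc13)CC[C@@H]2O[Si](C)(C)C(C)(C)C | intermediate
14 | (1S,4S)-4-(4-hydroxy-5-methoxynaphthalen-1-yl)-5-methoxy-1,2,3,4-tetrahydronaphthalen-1-ol | COc1cccc2c1[C@H](c1ccc(O)c3c(OC)cccc13)CC[C@@H]2O | target

Total step count: 10. Longest linear sequence: 9 steps (from 3 through steps 2, 3, 4, 5, 6, 7, 8, 9 and 10 to 14); the branch from 1 is 7 steps.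

Steps most likely to fail

Step 9. The hydrogen-atom transfer to the planar C4 radical may show poor facial selectivity. Chain transfer to this hindered, stabilized radical may also be slow enough for disproportionation to compete. The fallback sets out from 12 and separates ring closure from the setting of C4. A visible-light Pd-catalysed alkyl Heck-type cyclization (Pd(OAc)2, Xantphos, Cs2CO3, PhH, blue LEDs, rt) should form the same C2–C3 bond and end by β-hydride elimination. This gives the 1,2-dihydronaphthalene F1, with a trisubstituted C3=C4 double bond. Catalyst-controlled hydrogenation with [Ir(cod)(tBu-PHOX)]BArF under H2 in CH2Cl2 then delivers hydrogen to C4. The ligand enantiomer is chosen to match the bias of the C1 silyl ether. The route is rejoined at 13.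

Step 4. The geminal bis(boronate) may undergo double arylation, and the hindered alkenylboronate product may suffer protodeboronation. The fallback sets out from 5 and builds the alkenylboronate from a ketone. Bromine–lithium exchange (n-BuLi, THF, −78 °C) and acylation with N-methoxy-N-methylacetamide should give the naphthyl methyl ketone F2. Enolization and O-sulfonylation (KN(SiMe3)2, PhNTf2, THF, −78 °C) give the enol triflate F3. Miyaura borylation (B2pin2, PdCl2(PPh3)2, PPh3, KOPh, toluene, 50 °C) then rejoins the route at 7.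

Step 6. NBS may brominate the electron-rich 1,1-diarylethene or the naphthalene ring in competition with the silyl enol ether. The fallback sets out from 2 and places the halogenation before any alkene is present. α-Bromination with CuBr2 (EtOAc/CHCl3, reflux) should give the bromoketone triflate F4. CBS reduction ((R)-2-methyl-CBS-oxazaborolidine, BH3·SMe2, THF, 0 °C) gives the (R)-bromohydrin F5. Silylation (TBSOTf, 2,6-lutidine, CH2Cl2) gives its TBS ether F6. Suzuki–Miyaura coupling of F6 with 7 (Pd2(dba)3, SPhos, K3PO4, toluene/H2O, 80 °C) rejoins the route directly at 12.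

Further compounds
F1 | step 9 | tert-butyl{[(1S)-5-methoxy-4-{5-methoxy-4-[(triisopropylsilyl)oxy]naphthalen-1-yl}-1,2-dihydronaphthalen-1-yl]oxy}dimethylsilane | COc1cccc2c1C(c1ccc(O[Si](C(C)C)(C(C)C)C(C)C)c3c(OC)cccc13)=CC[C@@H]2O[Si](C)(C)C(C)(C)C
F2 | step 4 | 1-{5-methoxy-4-[(triisopropylsilyl)oxy]naphthalen-1-yl}ethan-1-one | CC(=O)c1ccc(O[Si](C(C)C)(C(C)C)C(C)C)c2c(OC)cccc12
F3 | step 4 | 1-{5-methoxy-4-[(triisopropylsilyl)oxy]naphthalen-1-yl}ethenyl trifluoromethanesulfonate | C=C(OS(=O)(=O)C(F)(F)F)c1ccc(O[Si](C(C)C)(C(C)C)C(C)C)c2c(OC)cccc12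
F4 | step 6 | 2-(bromoacetyl)-6-methoxyphenyl trifluoromethanesulfonate | BrCC(=O)c1cccc(OC)c1OS(=O)(=O)C(F)(F)F
F5 | step 6 | 2-[(1R)-2-bromo-1-hydroxyethyl]-6-methoxyphenyl trifluoromethanesulfonate | BrC[C@H](O)c1cccc(OC)c1OS(=O)(=O)C(F)(F)F
F6 | step 6 | 2-[(1R)-2-bromo-1-{[tert-butyl(dimethyl)silyl]oxy}ethyl]-6-methoxyphenyl trifluoromethanesulfonate | BrC[C@H](O[Si](C)(C)C(C)(C)C)c1cccc(OC)c1OS(=O)(=O)C(F)(F)F
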